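## Retrosynthetic overview

Locants follow the octahydroazulene numbering of the target; ring A is the cyclopentane, ring B the cycloheptene.

1. The target comes from its aryl O-silyl ether; ring B is closed last at C6–C7 by a nickel/chromium-catalysed alkenyl iodide–aldehyde coupling that also sets the C7 carbinol.
2. The C7 aldehyde is unmasked from a 1-(trimethylsilyl)vinyl group; before that, the C4 ester is made from a ring A diol and O-silyl vanillic acid (four steps from catechol).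
3. The diol comes from isopropyl addition (C3) to an anti aldol adduct (C3a–C4 bond) of a cyclopentanone enolate and (Z)-3-iodobut-2-enal (two steps from but-2-yn-1-ol).
4. The regiodefined enol silane comes from a copper-catalysed enantioselective conjugate addition of a silylvinylalane to 3-methylcyclopent-2-enone (C8–C8a bond, quaternary C8a).
5. Ring order: ring A is bought and elaborated first; ring B is formed last.

Assumption: the named antipode of the chiral ligand L2 (chromium step) is taken to give the configuration drawn; if it induces the opposite sense, its mirror image is used. For L1 (copper step), the ligand enantiomer that leads to 5 is found by trial.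

## Route

Step 1
Reactants: 1 3-methylcyclopent-2-en-1-one; 2 ethynyltrimethylsilane
Product: 5 triethyl({(3S)-3-methyl-3-[1-(trimethylsilyl)ethenyl]cyclopent-1-en-1-yl}oxy)silane, via vinylalane 3 (not isolated), via aluminium enolate 4 (not isolated)
Conditions: 2, i-Bu2AlH, hexane/THF, 55 °C; then 1, CuCl2·2H2O (5 mol %), Ag2(L1)2 (2.5 mol %; L1 = trans-1-(2,6-diethylphenyl)-4,5-diphenyl-3-(2-sulfonatophenyl)imidazolidin-2-ylidene, enantiomer chosen for the 3S configuration of 5), THF, −78 → −30 °C; then Et3SiOTf, −78 → 0 °C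
Reagents that add atoms: triethylsilyl trifluoromethanesulfonate, CC[Si](CC)(CC)OS(=O)(=O)C(F)(F)F
Why: Carbene–copper-catalysed enantioselective conjugate addition of the alkenylaluminium to the β-methyl enone puts the silylvinyl group on one enone face and creates the quaternary centre (3S, later C8a), and O-silylation of the aluminium enolate fixes its regiochemistry.

Step 2
Reactants: 6 but-2-yn-1-ol
Product: 8 (2Z)-3-iodobut-2-en-1-ol, via cyclic alkenylaluminate 7 (not isolated)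
Conditions: NaAlH2(OCH2CH2OMe)2, Et2O, 0 °C → rt; then EtOAc; then I2, THF, −78 → 0 °C
Reagents that add atoms: iodine, II
Why: Hydroxyl-directed trans-hydroalumination gives the five-membered alkenylaluminate with aluminium on C3, and iodinolysis with retention gives the Z iodide.

Step 3
Reactants: 8 (2Z)-3-iodobut-2-en-1-ol
Product: 9 (2Z)-3-iodobut-2-enal
Conditions: MnO2, CH2Cl2, rt, dark; used at once
Reagents that add atoms: none
Why: MnO2 oxidation of the allylic alcohol is neutral, so the Z geometry of the enal is kept.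

Step 4
Reactants: 5 triethyl({(3S)-3-methyl-3-[1-(trimethylsilyl)ethenyl]cyclopent-1-en-1-yl}oxy)silane; 9 (2Z)-3-iodobut-2-enal
Product: 12 (2S,3S)-2-[(1R,2Z)-1-hydroxy-3-iodobut-2-en-1-yl]-3-methyl-3-[1-(trimethylsilyl)ethenyl]cyclopentan-1-one, via lithium enolate 10 (not isolated), via dicyclohexylboron enolate 11 (not isolated)
Conditions: MeLi, THF, 0 °C → rt; (c-C6H11)2BCl, −78 °C; 9, −78 → −20 °C; then MeOH, pH 7 buffer, 30% H2O2, 0 °C
Reagents that add atoms: none
Why: Si→Li→B exchange keeps the enolate regiochemistry, the ring-locked E boron enolate reacts through a Zimmerman–Traxler chair to give the anti aldol (1'R relative to C2), and the aldehyde attacks the enolate face opposite the bulky silylvinyl group (cis to the methyl), which sets C2 (S) relative to the quaternary centre.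

Step 5
Reactants: 12 (2S,3S)-2-[(1R,2Z)-1-hydroxy-3-iodobut-2-en-1-yl]-3-methyl-3-[1-(trimethylsilyl)ethenyl]cyclopentan-1-one
Product: 13 (1R,2S,3S)-2-[(1R,2Z)-1-hydroxy-3-iodobut-2-en-1-yl]-3-methyl-1-(propan-2-yl)-3-[1-(trimethylsilyl)ethenyl]cyclopentan-1-ol
Conditions: i-PrMgCl (3 equiv), LaCl3·2LiCl (1 equiv), THF, −78 → −20 °C; aq. NH4Cl
Reagents that add atoms: isopropylmagnesium chloride, CC(C)[Mg]Cl
Why: Lanthanum-promoted Grignard 1,2-addition limits enolisation and retro-aldol cleavage, and the nucleophile adds to the ketone face anti to the C2 side chain and the pseudoaxial C3 methyl, so the new tertiary hydroxyl is cis to the side chain (1R).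

Step 6
Reactants: 14 benzene-1,2-diol
Product: 15 2-methoxyphenol
Conditions: MeI (1.0 equiv), K2CO3 (1.0 equiv), acetone, reflux; distillation
Reagents that add atoms: iodomethane, CI
Why: Williamson etherification with one equivalent of electrophile gives the mono-methyl ether, which is separated from diol and diether by distillation.

Step 7
Reactants: 15 2-methoxyphenol
Product: 16 4-bromo-2-methoxyphenol
Conditions: N-bromosuccinimide, MeCN, 0 °C
Reagents that add atoms: N-bromosuccinimide, O=C1CCC(=O)N1Br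
Why: Electrophilic aromatic bromination goes para to the free hydroxyl, the stronger director.

Step 8
Reactants: 16 4-bromo-2-methoxyphenol
Product: 17 (4-bromo-2-methoxyphenoxy)tri(propan-2-yl)silane
Conditions: i-Pr3SiCl, imidazole, DMF, rt
Reagents that add atoms: chlorotri(propan-2-yl)silane, CC(C)[Si](Cl)(C(C)C)C(C)C
Why: Imidazole-promoted O-silylation gives a phenol ether that survives organolithium, borane, mild peroxide and chromium conditions and is removed by fluoride at the end.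

Step 9
Reactants: 17 (4-bromo-2-methoxyphenoxy)tri(propan-2-yl)silane
Product: 19 3-methoxy-4-{[tri(propan-2-yl)silyl]oxy}benzoic acid, via aryllithium 18 (not isolated)
Conditions: n-BuLi, THF, −78 °C; CO2 (g); then 1 M HCl
Reagents that add atoms: carbon dioxide, O=C=O
Why: Bromine–lithium exchange is faster than any ortho-metalation at −78 °C, and carboxylation of the aryllithium gives the acid.

Step 10
Reactants: 13 (1R,2S,3S)-2-[(1R,2Z)-1-hydroxy-3-iodobut-2-en-1-yl]-3-methyl-1-(propan-2-yl)-3-[1-(trimethylsilyl)ethenyl]cyclopentan-1-ol; 19 3-methoxy-4-{[tri(propan-2-yl)silyl]oxy}benzoic acid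
Product: 21 (1R,2Z)-1-{(1S,2R,5S)-2-hydroxy-5-methyl-2-(propan-2-yl)-5-[1-(trimethylsilyl)ethenyl]cyclopentyl}-3-iodobut-2-en-1-yl 3-methoxy-4-{[tri(propan-2-yl)silyl]oxy}benzoate, via mixed anhydride 20 (not isolated)
Conditions: 19, 2,4,6-Cl3C6H2COCl, Et3N, THF, rt; then 13, DMAP, toluene, 40 °C
Reagents that add atoms: none
Why: Yamaguchi esterification: DMAP transfers the aroyl group of the mixed anhydride to the secondary allylic hydroxyl with retention at carbon, while the tertiary hydroxyl is too hindered to react.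

Step 11
Reactants: 21 (1R,2Z)-1-{(1S,2R,5S)-2-hydroxy-5-methyl-2-(propan-2-yl)-5-[1-(trimethylsilyl)ethenyl]cyclopentyl}-3-iodobut-2-en-1-yl 3-methoxy-4-{[tri(propan-2-yl)silyl]oxy}benzoate
Product: 23 (1R,2Z)-1-{(1S,2R,5S)-2-hydroxy-5-[2-hydroxy-1-(trimethylsilyl)ethyl]-5-methyl-2-(propan-2-yl)cyclopentyl}-3-iodobut-2-en-1-yl 3-methoxy-4-{[tri(propan-2-yl)silyl]oxy}benzoate (either epimer at the silyl-bearing carbon), via alkylborane 22 (not isolated)
Conditions: 9-BBN (3 equiv), THF, 0 → 50 °C; then 30% H2O2, aq. NaOAc, 0 °C → rt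
Reagents that add atoms: hydrogen peroxide, OO
Why: Hydroboration–oxidation puts boron on the terminal CH2 of the 1,1-disubstituted vinylsilane (anti-Markovnikov, β to silicon) and leaves the trisubstituted iodoalkene and the ester alone; the new silyl-bearing stereocentre is erased in step 12.

Step 12
Reactants: 23 (1R,2Z)-1-{(1S,2R,5S)-2-hydroxy-5-[2-hydroxy-1-(trimethylsilyl)ethyl]-5-methyl-2-(propan-2-yl)cyclopentyl}-3-iodobut-2-en-1-yl 3-methoxy-4-{[tri(propan-2-yl)silyl]oxy}benzoate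
Product: 25 (1R,2Z)-1-[(1S,2R,5R)-2-hydroxy-5-methyl-5-(2-oxoethyl)-2-(propan-2-yl)cyclopentyl]-3-iodobut-2-en-1-yl 3-methoxy-4-{[tri(propan-2-yl)silyl]oxy}benzoate, via α-silyl aldehyde 24 (not isolated)
Conditions: Dess–Martin periodinane, CH2Cl2, 0 °C → rt; then H2O-saturated SiO2, CH2Cl2, rt
Reagents that add atoms: none
Why: Dess–Martin oxidation gives an α-silyl aldehyde whose C–Si bond is cleaved by water through the silyl enol ether (1,3 carbon-to-oxygen silyl shift, then hydrolysis), unmasking the CH2CHO arm; the tertiary alcohol is trans to this arm and cannot form a lactol.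

Step 13
Reactants: 25 (1R,2Z)-1-[(1S,2R,5R)-2-hydroxy-5-methyl-5-(2-oxoethyl)-2-(propan-2-yl)cyclopentyl]-3-iodobut-2-en-1-yl 3-methoxy-4-{[tri(propan-2-yl)silyl]oxy}benzoate
Product: 26 (3R,3aS,4S,7R,8aR)-3,7-dihydroxy-6,8a-dimethyl-3-(propan-2-yl)-1,2,3,3a,4,7,8,8a-octahydroazulen-4-yl 3-methoxy-4-{[tri(propan-2-yl)silyl]oxy}benzoate
Conditions: CrCl2 (15 mol %), L2 (17 mol %; L2 = (S)-N-[2-(4-isopropyl-4,5-dihydrooxazol-2-yl)-6-methylphenyl]methanesulfonamide), 1,8-bis(dimethylamino)naphthalene (17 mol %), NiCl2(neocuproine) (3 mol %), Mn (2 equiv), Cp2ZrCl2 (1.2 equiv), LiCl (2 equiv), MeCN, 5 mM, rt; aq. work-up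
Reagents that add atoms: none
Why: Proposed new method: a ligand-controlled, chromium-catalytic Nozaki–Hiyama–Kishi carbocyclisation to a cycloheptenol, in which zerovalent nickel (from NiCl2(neocuproine) and Mn) inserts into the alkenyl C–I bond with retention of the Z geometry, the alkenyl group passes to the trivalent chromium–sulfonamide complex, and the alkenylchromium adds to the tethered aldehyde inside the chiral octahedral chromium sphere so that the oxazoline ligand, not the ring, picks the aldehyde face (7R, hydroxyl cis to the angular methyl), while Cp2ZrCl2 frees the alkoxide and Mn returns divalent chromium; the closest known reaction type is the catalytic asymmetric nickel/chromium alkenyl halide–aldehyde coupling (intermolecular and macrocyclic) and the stoichiometric, substrate-controlled NHK closure of medium rings.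

Step 14
Reactants: 26 (3R,3aS,4S,7R,8aR)-3,7-dihydroxy-6,8a-dimethyl-3-(propan-2-yl)-1,2,3,3a,4,7,8,8a-octahydroazulen-4-yl 3-methoxy-4-{[tri(propan-2-yl)silyl]oxy}benzoate
Product: 27 (3R,3aS,4S,7R,8aR)-3,7-dihydroxy-6,8a-dimethyl-3-(propan-2-yl)-1,2,3,3a,4,7,8,8a-octahydroazulen-4-yl 4-hydroxy-3-methoxybenzoate
Conditions: n-Bu4NF, AcOH (1:1), THF, 0 °C
Reagents that add atoms: none
Why: Buffered fluoride cleaves the aryl silyl ether (phenoxide is a good leaving group at silicon) without touching the ester or the allylic and tertiary alcohols.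

## Compound list

1 | 3-methylcyclopent-2-en-1-one | CC1=CC(=O)CC1 | starting material
2 | ethynyltrimethylsilane | C#C[Si](C)(C)C | starting material
3 | bis(2-methylpropyl)[1-(trimethylsilyl)ethenyl]alumane | C=C([Si](C)(C)C)[Al](CC(C)C)CC(C)C | intermediate (not isolated)
4 | bis(2-methylpropyl)({(3S)-3-methyl-3-[1-(trimethylsilyl)ethenyl]cyclopent-1-en-1-yl}oxy)alumane | C=C([Si](C)(C)C)[C@@]1(C)CCC(O[Al](CC(C)C)CC(C)C)=C1 | intermediate (not isolated)
5 | triethyl({(3S)-3-methyl-3-[1-(trimethylsilyl)ethenyl]cyclopent-1-en-1-yl}oxy)silane | C=C([Si](C)(C)C)[C@@]1(C)CCC(O[Si](CC)(CC)CC)=C1 | intermediate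
6 | but-2-yn-1-ol | CC#CCO | starting material
7 | sodium 2,2-bis(2-methoxyethoxy)-3-methyl-2,5-dihydro-1,2-oxaluminol-2-uide | [Na+].COCCO[Al-]1(OCCOC)OCC=C1C | intermediate (not isolated)
8 | (2Z)-3-iodobut-2-en-1-ol | C/C(I)=C/CO | intermediate
9 | (2Z)-3-iodobut-2-enal | C/C(I)=C/C=O | intermediate
10 | lithium (3S)-3-methyl-3-[1-(trimethylsilyl)ethenyl]cyclopent-1-en-1-olate | C=C([Si](C)(C)C)[C@@]1(C)CCC(O[Li])=C1 | intermediate (not isolated)
11 | dicyclohexyl({(3S)-3-methyl-3-[1-(trimethylsilyl)ethenyl]cyclopent-1-en-1-yl}oxy)borane | C=C([Si](C)(C)C)[C@@]1(C)CCC(OB(C2CCCCC2)C2CCCCC2)=C1 | intermediate (not isolated)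
12 | (2S,3S)-2-[(1R,2Z)-1-hydroxy-3-iodobut-2-en-1-yl]-3-methyl-3-[1-(trimethylsilyl)ethenyl]cyclopentan-1-one | C=C([Si](C)(C)C)[C@@]1(C)CCC(=O)[C@@H]1[C@@H](O)/C=C(/C)I | intermediate
13 | (1R,2S,3S)-2-[(1R,2Z)-1-hydroxy-3-iodobut-2-en-1-yl]-3-methyl-1-(propan-2-yl)-3-[1-(trimethylsilyl)ethenyl]cyclopentan-1-ol | C=C([Si](C)(C)C)[C@@]1(C)CC[C@@](O)(C(C)C)[C@@H]1[C@@H](O)/C=C(/C)I | intermediate
14 | benzene-1,2-diol | Oc1ccccc1O | starting material
15 | 2-methoxyphenol | COc1ccccc1O | intermediate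
16 | 4-bromo-2-methoxyphenol | COc1cc(Br)ccc1O | intermediate
17 | (4-bromo-2-methoxyphenoxy)tri(propan-2-yl)silane | COc1cc(Br)ccc1O[Si](C(C)C)(C(C)C)C(C)C | intermediate
18 | (3-methoxy-4-{[tri(propan-2-yl)silyl]oxy}phenyl)lithium | [Li]c1ccc(O[Si](C(C)C)(C(C)C)C(C)C)c(OC)c1 | intermediate (not isolated)
19 | 3-methoxy-4-{[tri(propan-2-yl)silyl]oxy}benzoic acid | COc1cc(C(=O)O)ccc1O[Si](C(C)C)(C(C)C)C(C)C | intermediate
20 | 3-methoxy-4-{[tri(propan-2-yl)silyl]oxy}benzoic 2,4,6-trichlorobenzoic anhydride | COc1cc(C(=O)OC(=O)c2c(Cl)cc(Cl)cc2Cl)ccc1O[Si](C(C)C)(C(C)C)C(C)C | intermediate (not isolated)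
21 | (1R,2Z)-1-{(1S,2R,5S)-2-hydroxy-5-methyl-2-(propan-2-yl)-5-[1-(trimethylsilyl)ethenyl]cyclopentyl}-3-iodobut-2-en-1-yl 3-methoxy-4-{[tri(propan-2-yl)silyl]oxy}benzoate | C=C([Si](C)(C)C)[C@@]1(C)CC[C@@](O)(C(C)C)[C@@H]1[C@@H](OC(=O)c2ccc(O[Si](C(C)C)(C(C)C)C(C)C)c(OC)c2)/C=C(/C)I | intermediate
22 | B-alkyl-9-borabicyclo[3.3.1]nonane adduct of 21 (boron on the terminal carbon; silyl-bearing carbon unassigned) | C[Si](C)(C)C(CB1C2CCCC1CCC2)[C@@]1(C)CC[C@@](O)(C(C)C)[C@@H]1[C@@H](OC(=O)c2ccc(O[Si](C(C)C)(C(C)C)C(C)C)c(OC)c2)/C=C(/C)I | intermediate (not isolated)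
23 | (1R,2Z)-1-{(1S,2R,5S)-2-hydroxy-5-[2-hydroxy-1-(trimethylsilyl)ethyl]-5-methyl-2-(propan-2-yl)cyclopentyl}-3-iodobut-2-en-1-yl 3-methoxy-4-{[tri(propan-2-yl)silyl]oxy}benzoate (silyl-bearing carbon unassigned) | OCC([Si](C)(C)C)[C@@]1(C)CC[C@@](O)(C(C)C)[C@@H]1[C@@H](OC(=O)c2ccc(O[Si](C(C)C)(C(C)C)C(C)C)c(OC)c2)/C=C(/C)I | intermediate
24 | (1R,2Z)-1-{(1S,2R,5S)-2-hydroxy-5-methyl-5-[2-oxo-1-(trimethylsilyl)ethyl]-2-(propan-2-yl)cyclopentyl}-3-iodobut-2-en-1-yl 3-methoxy-4-{[tri(propan-2-yl)silyl]oxy}benzoate (silyl-bearing carbon unassigned) | O=CC([Si](C)(C)C)[C@@]1(C)CC[C@@](O)(C(C)C)[C@@H]1[C@@H](OC(=O)c2ccc(O[Si](C(C)C)(C(C)C)C(C)C)c(OC)c2)/C=C(/C)I | intermediate (not isolated)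
25 | (1R,2Z)-1-[(1S,2R,5R)-2-hydroxy-5-methyl-5-(2-oxoethyl)-2-(propan-2-yl)cyclopentyl]-3-iodobut-2-en-1-yl 3-methoxy-4-{[tri(propan-2-yl)silyl]oxy}benzoate | O=CC[C@@]1(C)CC[C@@](O)(C(C)C)[C@@H]1[C@@H](OC(=O)c2ccc(O[Si](C(C)C)(C(C)C)C(C)C)c(OC)c2)/C=C(/C)I | intermediate
26 | (3R,3aS,4S,7R,8aR)-3,7-dihydroxy-6,8a-dimethyl-3-(propan-2-yl)-1,2,3,3a,4,7,8,8a-octahydroazulen-4-yl 3-methoxy-4-{[tri(propan-2-yl)silyl]oxy}benzoate | COc1cc(C(=O)O[C@H]2C=C(C)[C@H](O)C[C@@]3(C)CC[C@@](O)(C(C)C)[C@H]23)ccc1O[Si](C(C)C)(C(C)C)C(C)C | intermediate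
27 | (3R,3aS,4S,7R,8aR)-3,7-dihydroxy-6,8a-dimethyl-3-(propan-2-yl)-1,2,3,3a,4,7,8,8a-octahydroazulen-4-yl 4-hydroxy-3-methoxybenzoate | COc1cc(C(=O)O[C@H]2C=C(C)[C@H](O)C[C@@]3(C)CC[C@@](O)(C(C)C)[C@H]23)ccc1O | target

## Step count and risks

Total step count: 14.
Longest linear sequence: 9 steps (but-2-yn-1-ol through steps 2, 3, 4, 5, 10, 11, 12, 13, 14; the catechol branch, steps 6–14, is equally long).

Three steps most likely to fail:

Step 4 (aldol of a hindered enolate next to a quaternary carbon; the carbinol configuration may come out syn). The fallback sets out from 5 and comes back at 21. Enolate 10, made from 5 as before, is transmetalated with ClTi(Oi-Pr)3 to tris(propan-2-yloxy)titanium (3S)-3-methyl-3-[1-(trimethylsilyl)ethenyl]cyclopent-1-en-1-olate F1. Titanium enolates of ring-locked ketones add to aldehydes syn-selectively, so with 9 this gives (2S,3S)-2-[(1S,2Z)-1-hydroxy-3-iodobut-2-en-1-yl]-3-methyl-3-[1-(trimethylsilyl)ethenyl]cyclopentan-1-one F2. Isopropyl addition under the conditions of step 5 gives (1R,2S,3S)-2-[(1S,2Z)-1-hydroxy-3-iodobut-2-en-1-yl]-3-methyl-1-(propan-2-yl)-3-[1-(trimethylsilyl)ethenyl]cyclopentan-1-ol F3. A Mitsunobu esterification with acid 19 (n-Bu3P, 1,1'-(azodicarbonyl)dipiperidine, toluene, 60 °C) then inverts the carbinol carbon and gives ester 21 directly, so the C4 configuration is set by inversion instead of by the aldol.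

Step 5 (secondary Grignard on a hindered, enolisable β-hydroxy ketone; reduction, enolisation or retro-aldol may win). The fallback sets out from 12 and comes back at 13. The smaller, non-reducing sp2 nucleophile CH2=C(CH3)MgBr with CeCl3 (THF, −78 °C) gives (1S,2S,3S)-2-[(1R,2Z)-1-hydroxy-3-iodobut-2-en-1-yl]-3-methyl-1-(prop-1-en-2-yl)-3-[1-(trimethylsilyl)ethenyl]cyclopentan-1-ol F4. Diimide (2-nitrobenzenesulfonylhydrazide, Et3N, CH2Cl2, rt) then reduces the isopropenyl group to give 13; the silyl-bearing alkene is more hindered and the iodoalkene is inert to diimide, though selectivity between the two 1,1-disubstituted alkenes must be checked.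

Step 13 (the proposed new step; ring strain or a mismatched substrate bias may erode catalyst control at C7). The fallback uses known chemistry, sets out from 25 and comes back at 26. Stoichiometric Nozaki–Hiyama–Kishi cyclisation (CrCl2 4 equiv, NiCl2 1 mol %, DMSO/THF, 5 mM) closes ring B under substrate control and gives 26 together with (3R,3aS,4S,7S,8aR)-3,7-dihydroxy-6,8a-dimethyl-3-(propan-2-yl)-1,2,3,3a,4,7,8,8a-octahydroazulen-4-yl 3-methoxy-4-{[tri(propan-2-yl)silyl]oxy}benzoate F5. F5 is oxidised with Dess–Martin periodinane to (3R,3aS,4S,8aR)-3-hydroxy-6,8a-dimethyl-7-oxo-3-(propan-2-yl)-1,2,3,3a,4,7,8,8a-octahydroazulen-4-yl 3-methoxy-4-{[tri(propan-2-yl)silyl]oxy}benzoate F6. Luche reduction (NaBH4, CeCl3·7H2O, MeOH, −78 °C) is expected to deliver hydride anti to the angular methyl and return 26, so C7 is set by ketone reduction instead of in the C–C coupling.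

## Further compounds

F1 | step 4 | tris(propan-2-yloxy)titanium (3S)-3-methyl-3-[1-(trimethylsilyl)ethenyl]cyclopent-1-en-1-olate | C=C([Si](C)(C)C)[C@@]1(C)CCC(O[Ti](OC(C)C)(OC(C)C)OC(C)C)=C1
F2 | step 4 | (2S,3S)-2-[(1S,2Z)-1-hydroxy-3-iodobut-2-en-1-yl]-3-methyl-3-[1-(trimethylsilyl)ethenyl]cyclopentan-1-one | C=C([Si](C)(C)C)[C@@]1(C)CCC(=O)[C@@H]1[C@H](O)/C=C(/C)I
F3 | step 4 | (1R,2S,3S)-2-[(1S,2Z)-1-hydroxy-3-iodobut-2-en-1-yl]-3-methyl-1-(propan-2-yl)-3-[1-(trimethylsilyl)ethenyl]cyclopentan-1-ol | C=C([Si](C)(C)C)[C@@]1(C)CC[C@@](O)(C(C)C)[C@@H]1[C@H](O)/C=C(/C)I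
F4 | step 5 | (1S,2S,3S)-2-[(1R,2Z)-1-hydroxy-3-iodobut-2-en-1-yl]-3-methyl-1-(prop-1-en-2-yl)-3-[1-(trimethylsilyl)ethenyl]cyclopentan-1-ol | C=C([Si](C)(C)C)[C@@]1(C)CC[C@@](O)(C(C)=C)[C@@H]1[C@@H](O)/C=C(/C)I
F5 | step 13 | (3R,3aS,4S,7S,8aR)-3,7-dihydroxy-6,8a-dimethyl-3-(propan-2-yl)-1,2,3,3a,4,7,8,8a-octahydroazulen-4-yl 3-methoxy-4-{[tri(propan-2-yl)silyl]oxy}benzoate | COc1cc(C(=O)O[C@H]2C=C(C)[C@@H](O)C[C@@]3(C)CC[C@@](O)(C(C)C)[C@H]23)ccc1O[Si](C(C)C)(C(C)C)C(C)C
F6 | step 13 | (3R,3aS,4S,8aR)-3-hydroxy-6,8a-dimethyl-7-oxo-3-(propan-2-yl)-1,2,3,3a,4,7,8,8a-octahydroazulen-4-yl 3-methoxy-4-{[tri(propan-2-yl)silyl]oxy}benzoate | COc1cc(C(=O)O[C@H]2C=C(C)C(=O)C[C@@]3(C)CC[C@@](O)(C(C)C)[C@H]23)ccc1O[Si](C(C)C)(C(C)C)C(C)C
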